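**Retrosynthetic overview**
1. The exocyclic enone is unveiled last by elimination from a β-hydroxy ketone; both ring ketones come from silyl-protected secondary alcohols, and the cyclohexane carbinol from equatorial MeCeCl2 addition to a ketone.
2. Key disconnection: the linker bond at the cyclohexane, made by intermolecular aldol addition of the α′-lithium enolate of a benzoxepinone enone (right half) to a hydroazulene acetaldehyde (left half); dehydration and hydrogenation then give the saturated CH2–CH2 linker.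
3. Right half from (E)-geranylacetone: Shi bis-epoxidation, then one silyl-triflate cascade that closes the oxepane first and the cyclohexanone second (trans fusion); Saegusa oxidation blocks the wrong α-side.
4. Left half from 4,4-dimethylcyclohexenone: dienone, Cu-catalysed desymmetrising conjugate addition (first stereocentre), one-carbon ring expansion to the cycloheptadienone, SmI2 ketyl–enone closure of the cis-fused cyclopentanol.
5. Then hydroxymethylation next to the ketone (iodination/Stille), Luche reduction and Johnson–Claisen chirality transfer (side chain), hydroboration; ring order: cyclohexane → cycloheptane → cyclopentane (left), oxepane → cyclohexane (right), fragments joined last.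

Assumption: geranylacetone is purchased as the isomerically pure (5E)-isomer.

Atom labels used in names: seven-membered ring C1 (bears exocyclic C25), C2, C3, C4, C5, C6 (CMe2), C7; cyclopentane C4, C5, C24, C23, C22; linker C8 (on C7) and C9 (on C10); cyclohexane C10, C11 (angular CH3), C16, C20, C21, C18; oxepane C11, C12, C13, C14, C15 (CMe2), O, C16.

**Left half**

Step 1
Reactants: 1 4,4-dimethylcyclohex-2-en-1-one
Product: 2 4,4-dimethylcyclohexa-2,5-dien-1-one
Conditions: DDQ (1.3 equiv), 1,4-dioxane, reflux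
Reagents that add atoms: none
Why: DDQ dehydrogenation of a 4,4-disubstituted cyclohexenone gives the symmetrical cross-conjugated dienone, which cannot aromatise because C4 is quaternary.

Step 2
Reactants: 3 2-(2-bromoethyl)-2-methyl-1,3-dioxolane
Product: 5 bis[2-(2-methyl-1,3-dioxolan-2-yl)ethyl]zinc, via Grignard reagent 4 (not isolated)
Conditions: Mg, THF, 25–35 °C; ZnCl2 (0.5 equiv relative to the bromide), 0 °C; 1,4-dioxane, filter, solution used directly
Reagents that add atoms: zinc dichloride, Cl[Zn]Cl; 2-(2-bromoethyl)-2-methyl-1,3-dioxolane (the second molar equivalent of the bromide that each zinc takes up), CC1(CCBr)OCCO1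
Why: Grignard formation followed by transmetalation, in which two molecules of the Grignard reagent deliver both alkyl groups to one zinc, and precipitation of the magnesium halide with dioxane gives the salt-free dialkylzinc that the enantioselective conjugate addition needs.

Step 3
Reactants: 2 4,4-dimethylcyclohexa-2,5-dien-1-one; 5 bis[2-(2-methyl-1,3-dioxolan-2-yl)ethyl]zinc
Product: 6 (R)-4,4-dimethyl-5-[2-(2-methyl-1,3-dioxolan-2-yl)ethyl]cyclohex-2-en-1-one
Conditions: Cu(OTf)2 (2 mol%), (S,R,R)-O,O′-(1,1′-binaphthyl-2,2′-diyl) N,N-bis(1-phenylethyl)phosphoramidite (4 mol%), toluene, −30 °C; aq. NH4Cl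
Reagents that add atoms: none
Why: Copper–phosphoramidite-catalysed asymmetric conjugate addition desymmetrises the dienone at one of its two homotopic enone units and stops at the zinc enolate; the (S,R,R) ligand, which gives (S)-3-alkylcyclohexanones from cyclohexenone, attacks the same enone face here and sets C5 as R.

Step 4
Reactants: 6 (R)-4,4-dimethyl-5-[2-(2-methyl-1,3-dioxolan-2-yl)ethyl]cyclohex-2-en-1-one
Product: 7 trimethyl{[(3R)-4,4-dimethyl-3-[2-(2-methyl-1,3-dioxolan-2-yl)ethyl]cyclohexa-1,5-dien-1-yl]oxy}silane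
Conditions: LiN(i-Pr)2, THF, −78 °C; Me3SiCl
Reagents that add atoms: chlorotrimethylsilane, C[Si](C)(C)Cl
Why: Kinetic α′-deprotonation (the only acidic site, since the γ-carbon is quaternary) and O-silylation give the 2-silyloxy diene that fixes where the extra ring carbon will be inserted.

Step 5
Reactants: 7 trimethyl{[(3R)-4,4-dimethyl-3-[2-(2-methyl-1,3-dioxolan-2-yl)ethyl]cyclohexa-1,5-dien-1-yl]oxy}silane
Product: 8 trimethyl{[4,4-dimethyl-5-[2-(2-methyl-1,3-dioxolan-2-yl)ethyl]bicyclo[4.1.0]hept-2-en-1-yl]oxy}silane (cyclopropane CH2 trans to the side chain)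
Conditions: Et2Zn, CH2I2, CH2Cl2, 0 °C; aq. NH4Cl
Reagents that add atoms: diiodomethane, ICI
Why: Furukawa–Simmons–Smith cyclopropanation occurs at the electron-rich silyl enol ether double bond, opposite the side chain, and leaves the other ring alkene untouched; the two cyclopropane centres are destroyed in the next step.

Step 6
Reactants: 8 trimethyl{[4,4-dimethyl-5-[2-(2-methyl-1,3-dioxolan-2-yl)ethyl]bicyclo[4.1.0]hept-2-en-1-yl]oxy}silane
Product: 11 (R)-4,4-dimethyl-5-(3-oxobutyl)cyclohepta-2,6-dien-1-one, via chloro ketone 9 (not isolated), via dienone ketal 10 (not isolated)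
Conditions: FeCl3, DMF, 0 °C → rt; NaOAc, MeOH, reflux; 1 M HCl, THF, rt
Reagents that add atoms: water, O
Why: Ito–Saegusa ring expansion: FeCl3 oxidises the silyloxycyclopropane with cleavage of the internal bond to the ring-enlarged β-chloro ketone, acetate-mediated E1cB loss of HCl gives the cross-conjugated cycloheptadienone, and aqueous acid hydrolyses the ketal without touching C5.

Step 7
Reactants: 11 (R)-4,4-dimethyl-5-(3-oxobutyl)cyclohepta-2,6-dien-1-one
Product: 12 (3R,3aR,8aR)-3-hydroxy-3,8,8-trimethyl-2,3,3a,4,8,8a-hexahydroazulen-5(1H)-one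
Conditions: SmI2 (2.2 equiv), t-BuOH (2 equiv), THF, −78 °C
Reagents that add atoms: none
Why: SmI2 ketyl–olefin (reductive keto–enone) cyclisation closes 5-exo on the β-carbon C4 of the nearer enone, which forces the cis ring fusion because the tether sits on C5; the samarium-bound oxygen stays anti to C3, so the C22 hydroxyl ends up cis to H-4 and the methyl on the concave face, and protonation of the cross-conjugated dienolate at C3 leaves the C1=C7 enone intact.

Step 8
Reactants: 12 (3R,3aR,8aR)-3-hydroxy-3,8,8-trimethyl-2,3,3a,4,8,8a-hexahydroazulen-5(1H)-one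
Product: 13 (3R,3aR,8aR)-3,8,8-trimethyl-3-(triethylsilyloxy)-2,3,3a,4,8,8a-hexahydroazulen-5(1H)-one
Conditions: Et3SiOTf, 2,6-lutidine, CH2Cl2, −78 → 0 °C
Reagents that add atoms: triethylsilyl trifluoromethanesulfonate, CC[Si](CC)(CC)OS(=O)(=O)C(F)(F)F
Why: A silyl triflate with a hindered pyridine base silylates even a tertiary alcohol and protects C22–OH through the hot, weakly acidic Claisen step.

Step 9
Reactants: 13 (3R,3aR,8aR)-3,8,8-trimethyl-3-(triethylsilyloxy)-2,3,3a,4,8,8a-hexahydroazulen-5(1H)-one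
Product: 14 C1-iodo enone (6-iodo derivative of 13)
Conditions: I2, pyridine, CH2Cl2, rt
Reagents that add atoms: iodine, II
Why: α-Iodination of the enone by the pyridine addition–iodination–elimination sequence, which works for 4,4-dimethylcycloalkenones, puts a cross-coupling handle on C1.

Step 10
Reactants: 14 C1-iodo enone
Product: 15 C1-hydroxymethyl enone (C25–OH)
Conditions: Bu3SnCH2OH, Pd(PPh3)4 (5 mol%), 1,4-dioxane, 90 °C
Reagents that add atoms: (tributylstannyl)methanol, CCCC[Sn](CCCC)(CCCC)CO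
Why: Stille coupling of the alkenyl iodide with the hydroxymethyl stannane installs the future exocyclic carbon C25 regiospecifically on C1.

Step 11
Reactants: 15 C1-hydroxymethyl enone
Product: 16 C25 tert-butyldiphenylsilyl ether of 15
Conditions: t-BuPh2SiCl, imidazole, DMF, rt
Reagents that add atoms: tert-butyl(chloro)diphenylsilane, CC(C)(C)[Si](Cl)(c1ccccc1)c1ccccc1
Why: Routine silylation of the primary allylic alcohol with a robust group that survives every step up to step 28.

Step 12
Reactants: 16 C25 tert-butyldiphenylsilyl ether enone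
Product: 17 (2S)-allylic alcohol (azulene locants 3R,3aR,5S,8aR; C2–OH cis to the cyclopentane ring bonds, trans to H-4 and H-5)
Conditions: NaBH4, CeCl3·7H2O, MeOH, −40 °C
Reagents that add atoms: none
Why: Luche 1,2-reduction, in which hydride is expected to approach from the convex face of the cis-fused bicycle (the face of H-4 and H-5), placing the C2 hydroxyl on the face of the cyclopentane, as the next step requires.

Step 13
Reactants: 17 (2S)-allylic alcohol
Product: 18 ethyl ester with CH2CO2Et on C7 (C7–C8 bond cis to the cyclopentane; H-7 cis to H-5) and a C1=C2 double bond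
Conditions: MeC(OEt)3, EtCO2H (cat.), xylene, 140 °C
Reagents that add atoms: triethyl orthoacetate, CCOC(C)(OCC)OCC
Why: Johnson–Claisen rearrangement, in which the ketene acetal on the C2 oxygen delivers the two-carbon chain suprafacially to C7 through a six-membered transition state, so the C2 configuration is transferred to C7 even next to the quaternary C6.

Step 14
Reactants: 18 Claisen ethyl ester
Product: 19 C2 secondary alcohol (H-1 and 2-OH both trans to the C7 side chain)
Conditions: BH3·THF, THF, 0 °C → rt; H2O2, aq. NaOAc, 0 °C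
Reagents that add atoms: hydrogen peroxide, OO
Why: Hydroboration–oxidation of the trisubstituted alkene puts oxygen on the less substituted C2 and hydrogen on C1 by syn addition opposite the C7 chain; both new centres later become trigonal, so their configuration does not matter.

Step 15
Reactants: 19 C2 secondary alcohol
Product: 20 C2 triethylsilyl ether of 19
Conditions: Et3SiCl, imidazole, DMF, rt
Reagents that add atoms: chlorotriethylsilane, CC[Si](Cl)(CC)CC
Why: Routine silylation, so that the coupling partner carries no acidic proton.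

Step 16
Reactants: 20 bis(triethylsilyl) ethyl ester
Product: 21 left-half aldehyde (C9 aldehyde)
Conditions: i-Bu2AlH (1.1 equiv), CH2Cl2, −78 °C; aq. KNaC4H4O6
Reagents that add atoms: none
Why: Low-temperature i-Bu2AlH reduction stops at the tetrahedral aluminium hemiacetal, which releases the aldehyde on work-up.

**Right half**

Step 17
Reactants: 22 (5E)-6,10-dimethylundeca-5,9-dien-2-one [(E)-geranylacetone]
Product: 23 (5R,6R,9R)-5,6:9,10-diepoxy-6,10-dimethylundecan-2-one
Conditions: D-fructose-derived Shi ketone (0.3 equiv per alkene), KHSO5 (as 2KHSO5·KHSO4·K2SO4), K2CO3, Bu4NHSO4, MeCN–CH2(OMe)2–aq. Na2B4O7 buffer, 0 °C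
Reagents that add atoms: potassium peroxymonosulfate, [K+].[O-]S(=O)(=O)OO
Why: Shi asymmetric epoxidation, in which the chiral dioxirane epoxidises both trisubstituted alkenes through the spiro transition state with the same facial sense, giving the (R,R) and (R) epoxides.

Step 18
Reactants: 23 (5R,6R,9R)-diepoxy ketone
Product: 24 triethyl{[(5R,6R,9R)-5,6:9,10-diepoxy-6,10-dimethylundec-1-en-2-yl]oxy}silane
Conditions: LiN(i-Pr)2, THF, −78 °C; Et3SiCl
Reagents that add atoms: chlorotriethylsilane, CC[Si](Cl)(CC)CC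
Why: Kinetic deprotonation of the methyl ketone at the methyl group (the epoxides are inert to the amide base at −78 °C) and O-silylation give the terminal silyl enol ether that will terminate the cascade.

Step 19
Reactants: 24 diepoxy silyl enol ether
Product: 25 (3R,5aR,9aR)-2,2,5a-trimethyl-3-(triethylsilyloxy)-3,4,5,5a,6,8,9,9a-octahydro-1-benzoxepin-7(2H)-one
Conditions: Et3SiOTf (1.1 equiv), 2,6-di-tert-butyl-4-methylpyridine, CH2Cl2, −78 °C; aq. NaHCO3
Reagents that add atoms: triethylsilyl trifluoromethanesulfonate, CC[Si](CC)(CC)OS(=O)(=O)C(F)(F)F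
Why: Silyl-triflate-triggered epoxide-opening cascade (tandem oxa- and carbacyclisation): the silylated terminal epoxide is attacked at its tertiary carbon by the internal epoxide oxygen, and the resulting epoxonium ion is opened with inversion at C11 by the enol ether, so the oxepane and then the cyclohexanone close trans-fused with C11, C14 and C16 set by two stereospecific anti openings; the enol ether's own silyl group leaves as Et3SiOTf.

Step 20
Reactants: 25 bicyclic ketone
Product: 26 C18 trimethylsilyl enol ether (C18=C21)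
Conditions: LiN(i-Pr)2, THF, −78 °C; Me3SiCl
Reagents that add atoms: chlorotrimethylsilane, C[Si](C)(C)Cl
Why: Kinetic deprotonation of the 3,3-disubstituted cyclohexanone occurs at C21, away from the quaternary C11, and O-silylation fixes that regiochemistry.

Step 21
Reactants: 26 trimethylsilyl enol ether
Product: 27 (3R,5aR,9aR)-2,2,5a-trimethyl-3-(triethylsilyloxy)-3,4,5,5a,6,9a-hexahydro-1-benzoxepin-7(2H)-one
Conditions: Pd(OAc)2 (1.1 equiv), MeCN, rt
Reagents that add atoms: none
Why: Saegusa–Ito oxidation (palladation of the silyl enol ether, then β-hydride elimination) gives the enone, in which C21 is no longer enolisable, so C10 becomes the only site of kinetic deprotonation.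

**Union and completion**

Step 22
Reactants: 27 right-half enone; 21 left-half aldehyde
Product: 28 aldol adduct (β-hydroxy ketone with the new C9–C10 bond; mixture at C9 and C10)
Conditions: LiN(i-Pr)2, THF, −78 °C, 27, 30 min; then 21, −78 °C; aq. NH4Cl
Reagents that add atoms: none
Why: Intermolecular aldol addition: kinetic α′-deprotonation of 27 gives the cross-conjugated lithium enolate at C10, which adds to the aldehyde carbon C9 and joins the two halves; the two new centres are erased or reset in steps 23 and 24.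

Step 23
Reactants: 28 aldol adduct
Product: 30 C9=C10/C20=C21 dienone, via aldol mesylate 29 (not isolated)
Conditions: MsCl, Et3N, CH2Cl2, 0 °C; DBU, rt
Reagents that add atoms: none
Why: Mesylation of the aldol and E1cB elimination with DBU complete the aldol condensation to the conjugated alkylidene ketone.

Step 24
Reactants: 30 dienone
Product: 31 saturated C18 ketone (H-10 trans to the C11 methyl; side chain equatorial)
Conditions: H2 (1 atm), Pd/C, EtOAc, rt
Reagents that add atoms: none
Why: Heterogeneous hydrogenation saturates both conjugated C=C bonds and adds hydrogen to C10 from the face opposite the axial C11 methyl, giving the equatorial side chain, which is also the thermodynamic configuration at this epimerisable centre.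

Step 25
Reactants: 31 saturated C18 ketone
Product: 32 C18 tertiary alcohol (18-OH axial, cis to the C11 methyl)
Conditions: MeLi, CeCl3, THF, −78 °C; aq. NH4Cl
Reagents that add atoms: methyllithium, [Li]C
Why: Organocerium 1,2-addition avoids enolisation of the hindered ketone; the axial trajectory is blocked by the syn-axial C11 methyl, so the methyl enters equatorially and the C18 hydroxyl becomes axial, as in the target.

Step 26
Reactants: 32 C18 tertiary alcohol
Product: 33 tetraol (2-, 14-, 18- and 22-OH free; C25 tert-butyldiphenylsilyl ether kept)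
Conditions: camphorsulfonic acid (0.2 equiv), MeOH–CH2Cl2, 0 °C → rt
Reagents that add atoms: none
Why: Mild acid-catalysed methanolysis removes the three triethylsilyl ethers, while the tert-butyldiphenylsilyl ether is stable to these conditions.

Step 27
Reactants: 33 tetraol
Product: 34 C2,C14-diketone
Conditions: Dess–Martin periodinane, CH2Cl2, rt
Reagents that add atoms: none
Why: Dess–Martin oxidation converts the two secondary alcohols into ketones under neutral conditions and cannot oxidise the tertiary alcohols.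

Step 28
Reactants: 34 C2,C14-diketone
Product: 35 C25 primary alcohol (β-hydroxy ketone)
Conditions: Bu4NF, AcOH, THF, 0 °C → rt
Reagents that add atoms: none
Why: Buffered fluoride cleaves the last silyl ether to the β-hydroxy ketone without retro-aldol loss of formaldehyde.

Step 29
Reactants: 35 C25 primary alcohol
Product: 37 CNP0316622.2 (target), via primary mesylate 36 (not isolated)
Conditions: MsCl (1.3 equiv), Et3N, CH2Cl2, −20 → 0 °C
Reagents that add atoms: none
Why: Selective mesylation of the only primary alcohol and spontaneous E1cB elimination of the β-mesyloxy ketone create the exocyclic C1=C25 methylene regiospecifically, while the tertiary alcohols do not react at low temperature.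

**Compound list**

1 | 4,4-dimethylcyclohex-2-en-1-one | CC1(C)CCC(=O)C=C1 | starting material
2 | 4,4-dimethylcyclohexa-2,5-dien-1-one | CC1(C)C=CC(=O)C=C1 | intermediate
3 | 2-(2-bromoethyl)-2-methyl-1,3-dioxolane | CC1(CCBr)OCCO1 | starting material
4 | [2-(2-methyl-1,3-dioxolan-2-yl)ethyl]magnesium bromide (not isolated) | CC1(CC[Mg]Br)OCCO1 | intermediate
5 | bis[2-(2-methyl-1,3-dioxolan-2-yl)ethyl]zinc | CC1(CC[Zn]CCC2(C)OCCO2)OCCO1 | intermediate
6 | (R)-4,4-dimethyl-5-[2-(2-methyl-1,3-dioxolan-2-yl)ethyl]cyclohex-2-en-1-one | O=C1C=CC(C)(C)[C@H](CCC2(C)OCCO2)C1 | intermediate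
7 | trimethyl{[(3R)-4,4-dimethyl-3-[2-(2-methyl-1,3-dioxolan-2-yl)ethyl]cyclohexa-1,5-dien-1-yl]oxy}silane | C[Si](C)(C)OC1=C[C@@H](CCC2(C)OCCO2)C(C)(C)C=C1 | intermediate
8 | trimethyl{[4,4-dimethyl-5-[2-(2-methyl-1,3-dioxolan-2-yl)ethyl]bicyclo[4.1.0]hept-2-en-1-yl]oxy}silane, cyclopropane CH2 trans to the side chain | C[Si](C)(C)O[C@@]12C[C@@H]1[C@@H](CCC3(C)OCCO3)C(C)(C)C=C2 | intermediate
9 | 6-chloro-4,4-dimethyl-5-[2-(2-methyl-1,3-dioxolan-2-yl)ethyl]cyclohept-2-en-1-one, C5 as in 6, C6 epimers (not isolated) | O=C1CC(Cl)[C@@H](CCC2(C)OCCO2)C(C)(C)C=C1 | intermediate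
10 | (R)-4,4-dimethyl-5-[2-(2-methyl-1,3-dioxolan-2-yl)ethyl]cyclohepta-2,6-dien-1-one (not isolated) | O=C1C=C[C@@H](CCC2(C)OCCO2)C(C)(C)C=C1 | intermediate
11 | (R)-4,4-dimethyl-5-(3-oxobutyl)cyclohepta-2,6-dien-1-one | O=C1C=C[C@@H](CCC(C)=O)C(C)(C)C=C1 | intermediate
12 | (3R,3aR,8aR)-3-hydroxy-3,8,8-trimethyl-2,3,3a,4,8,8a-hexahydroazulen-5(1H)-one (cis-fused; OH cis to H-3a) | O=C1C[C@@H]2[C@@H](CC[C@@]2(C)O)C(C)(C)C=C1 | intermediate
13 | (3R,3aR,8aR)-3,8,8-trimethyl-3-(triethylsilyloxy)-2,3,3a,4,8,8a-hexahydroazulen-5(1H)-one | O=C1C[C@@H]2[C@@H](CC[C@@]2(C)O[Si](CC)(CC)CC)C(C)(C)C=C1 | intermediate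
14 | (3R,3aR,8aR)-6-iodo-3,8,8-trimethyl-3-(triethylsilyloxy)-2,3,3a,4,8,8a-hexahydroazulen-5(1H)-one | O=C1C[C@@H]2[C@@H](CC[C@@]2(C)O[Si](CC)(CC)CC)C(C)(C)C=C1I | intermediate
15 | 6-(hydroxymethyl) analogue of 13 (C25–OH on C1) | O=C1C[C@@H]2[C@@H](CC[C@@]2(C)O[Si](CC)(CC)CC)C(C)(C)C=C1CO | intermediate
16 | 6-({[tert-butyl(diphenyl)silyl]oxy}methyl) analogue of 13 | O=C1C[C@@H]2[C@@H](CC[C@@]2(C)O[Si](CC)(CC)CC)C(C)(C)C=C1CO[Si](c1ccccc1)(c1ccccc1)C(C)(C)C | intermediate
17 | (3R,3aR,5S,8aR)-6-({[tert-butyl(diphenyl)silyl]oxy}methyl)-3,8,8-trimethyl-3-(triethylsilyloxy)-1,2,3,3a,4,5,8,8a-octahydroazulen-5-ol (5-OH cis to the cyclopentane ring bonds) | O[C@H]1C[C@@H]2[C@@H](CC[C@@]2(C)O[Si](CC)(CC)CC)C(C)(C)C=C1CO[Si](c1ccccc1)(c1ccccc1)C(C)(C)C | intermediate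
18 | ethyl ester: CH2CO2Et on C7 (cis to the cyclopentane, H-7 cis to H-5), C1=C2 alkene with C25H2OSi(t-Bu)Ph2 on C1, OSiEt3 on C22 | CC(C)(C)[Si](c1ccccc1)(c1ccccc1)OCC1=CC[C@@H]2[C@@H](CC[C@@]2(C)O[Si](CC)(CC)CC)C(C)(C)[C@H]1CC(=O)OCC | intermediate
19 | C2 alcohol from 18 (H-1 and 2-OH trans to the C7 chain) | CC(C)(C)[Si](c1ccccc1)(c1ccccc1)OC[C@H]1[C@H](O)C[C@@H]2[C@@H](CC[C@@]2(C)O[Si](CC)(CC)CC)C(C)(C)[C@H]1CC(=O)OCC | intermediate
20 | C2 triethylsilyl ether of 19 | CC(C)(C)[Si](c1ccccc1)(c1ccccc1)OC[C@H]1[C@H](O[Si](CC)(CC)CC)C[C@@H]2[C@@H](CC[C@@]2(C)O[Si](CC)(CC)CC)C(C)(C)[C@H]1CC(=O)OCC | intermediate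
21 | left-half aldehyde (C9 aldehyde of 20) | CC(C)(C)[Si](c1ccccc1)(c1ccccc1)OC[C@H]1[C@H](O[Si](CC)(CC)CC)C[C@@H]2[C@@H](CC[C@@]2(C)O[Si](CC)(CC)CC)C(C)(C)[C@H]1CC=O | intermediate
22 | (5E)-6,10-dimethylundeca-5,9-dien-2-one | CC(=O)CC/C=C(\C)CCC=C(C)C | starting material
23 | (5R,6R,9R)-5,6:9,10-diepoxy-6,10-dimethylundecan-2-one | CC(=O)CC[C@H]1O[C@]1(C)CC[C@H]1OC1(C)C | intermediate
24 | triethyl{[(5R,6R,9R)-5,6:9,10-diepoxy-6,10-dimethylundec-1-en-2-yl]oxy}silane | C=C(O[Si](CC)(CC)CC)CC[C@H]1O[C@]1(C)CC[C@H]1OC1(C)C | intermediate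
25 | (3R,5aR,9aR)-2,2,5a-trimethyl-3-(triethylsilyloxy)-3,4,5,5a,6,8,9,9a-octahydro-1-benzoxepin-7(2H)-one (trans-fused) | O=C1C[C@@]2(C)CC[C@@H](O[Si](CC)(CC)CC)C(C)(C)O[C@@H]2CC1 | intermediate
26 | trimethylsilyl enol ether of 25 (C18=C21) | C[Si](C)(C)OC1=CC[C@H]2OC(C)(C)[C@H](O[Si](CC)(CC)CC)CC[C@]2(C)C1 | intermediate
27 | (3R,5aR,9aR)-2,2,5a-trimethyl-3-(triethylsilyloxy)-3,4,5,5a,6,9a-hexahydro-1-benzoxepin-7(2H)-one | O=C1C[C@@]2(C)CC[C@@H](O[Si](CC)(CC)CC)C(C)(C)O[C@@H]2C=C1 | intermediate
28 | aldol adduct, C9 carbinol, C9/C10 diastereomer mixture | CC(C)(C)[Si](c1ccccc1)(c1ccccc1)OC[C@H]1[C@H](O[Si](CC)(CC)CC)C[C@@H]2[C@@H](CC[C@@]2(C)O[Si](CC)(CC)CC)C(C)(C)[C@H]1CC(O)C1[C@@]2(C)CC[C@@H](O[Si](CC)(CC)CC)C(C)(C)O[C@@H]2C=CC1=O | intermediate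
29 | C9 mesylate of 28 (not isolated) | CC(C)(C)[Si](c1ccccc1)(c1ccccc1)OC[C@H]1[C@H](O[Si](CC)(CC)CC)C[C@@H]2[C@@H](CC[C@@]2(C)O[Si](CC)(CC)CC)C(C)(C)[C@H]1CC(OS(C)(=O)=O)C1[C@@]2(C)CC[C@@H](O[Si](CC)(CC)CC)C(C)(C)O[C@@H]2C=CC1=O | intermediate
30 | cross-conjugated dienone (C9=C10, E/Z mixture; C20=C21) | CC(C)(C)[Si](c1ccccc1)(c1ccccc1)OC[C@H]1[C@H](O[Si](CC)(CC)CC)C[C@@H]2[C@@H](CC[C@@]2(C)O[Si](CC)(CC)CC)C(C)(C)[C@H]1CC=C1[C@@]2(C)CC[C@@H](O[Si](CC)(CC)CC)C(C)(C)O[C@@H]2C=CC1=O | intermediate
31 | saturated C18 ketone (H-10 trans to C11–CH3) | CC(C)(C)[Si](c1ccccc1)(c1ccccc1)OC[C@H]1[C@H](O[Si](CC)(CC)CC)C[C@@H]2[C@@H](CC[C@@]2(C)O[Si](CC)(CC)CC)C(C)(C)[C@H]1CC[C@@H]1[C@@]2(C)CC[C@@H](O[Si](CC)(CC)CC)C(C)(C)O[C@@H]2CCC1=O | intermediate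
32 | C18 tertiary alcohol (18-OH cis to C11–CH3) | CC(C)(C)[Si](c1ccccc1)(c1ccccc1)OC[C@H]1[C@H](O[Si](CC)(CC)CC)C[C@@H]2[C@@H](CC[C@@]2(C)O[Si](CC)(CC)CC)C(C)(C)[C@H]1CC[C@@H]1[C@@]2(C)CC[C@@H](O[Si](CC)(CC)CC)C(C)(C)O[C@@H]2CC[C@]1(C)O | intermediate
33 | tetraol, C25 tert-butyldiphenylsilyl ether | CC(C)(C)[Si](c1ccccc1)(c1ccccc1)OC[C@H]1[C@H](O)C[C@@H]2[C@@H](CC[C@@]2(C)O)C(C)(C)[C@H]1CC[C@@H]1[C@@]2(C)CC[C@@H](O)C(C)(C)O[C@@H]2CC[C@]1(C)O | intermediate
34 | C2,C14-diketone, C25 tert-butyldiphenylsilyl ether | CC(C)(C)[Si](c1ccccc1)(c1ccccc1)OC[C@H]1C(=O)C[C@@H]2[C@@H](CC[C@@]2(C)O)C(C)(C)[C@H]1CC[C@@H]1[C@@]2(C)CCC(=O)C(C)(C)O[C@@H]2CC[C@]1(C)O | intermediate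
35 | C25 primary alcohol (β-hydroxy ketone) | OC[C@H]1C(=O)C[C@@H]2[C@@H](CC[C@@]2(C)O)C(C)(C)[C@H]1CC[C@@H]1[C@@]2(C)CCC(=O)C(C)(C)O[C@@H]2CC[C@]1(C)O | intermediate
36 | C25 mesylate of 35 (not isolated) | CS(=O)(=O)OC[C@H]1C(=O)C[C@@H]2[C@@H](CC[C@@]2(C)O)C(C)(C)[C@H]1CC[C@@H]1[C@@]2(C)CCC(=O)C(C)(C)O[C@@H]2CC[C@]1(C)O | intermediate
37 | CNP0316622.2 | C=C1C(=O)C[C@@H]2[C@@H](CC[C@@]2(C)O)C(C)(C)[C@H]1CC[C@@H]1[C@@]2(C)CCC(=O)C(C)(C)O[C@@H]2CC[C@]1(C)O | target

**Totals and risks**

Total steps: 29. Longest linear sequence: 23 steps (steps 1, 3–16 and 22–29, from 1 to 37).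

The three steps most likely to fail:

Step 7 (SmI2 closure; the dienone itself may be reduced faster than it is attacked). The fallback sets out from 11 and comes back at 13. Because the cross-conjugated dienone has no enolisable α-hydrogen, LiN(i-Pr)2 and Et3SiCl (THF, −78 °C) convert only the methyl ketone of 11 into the terminal triethylsilyl enol ether F1. A hydrogen-atom-transfer radical conjugate addition (iron tris(acetylacetonate) Fe(acac)3, PhSiH3, EtOH, 60 °C) then generates the tertiary α-silyloxy radical at C22, which closes 5-exo on C4 and gives the silyl ether 13 directly, so step 8 is skipped.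

Step 12 (facial selectivity of the hydride is predicted, not proven). The fallback sets out from 16 and comes back at 17. If the reduction gives mainly the C2-epimeric allylic alcohol F2, Mitsunobu inversion (4-nitrobenzoic acid, PPh3, diisopropyl azodicarboxylate, THF) gives the inverted 4-nitrobenzoate F3, and methanolysis (K2CO3, MeOH) delivers 17.

Step 22 (hindered lithium enolate and an enolisable aldehyde; proton transfer or retro-aldol may lower conversion). The fallback sets out from 27 and comes back at 28. The α′-enolate of 27 is trapped as the trimethylsilyl dienol ether F4 (LiN(i-Pr)2, Me3SiCl, THF, −78 °C) and added to aldehyde 21 with BF3·OEt2 in CH2Cl2 at −78 °C (Mukaiyama aldol), which avoids a basic enolate and gives 28 after aqueous work-up.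

**Further compounds**

F1 | step 7 | (R)-4,4-dimethyl-5-[3-(triethylsilyloxy)but-3-en-1-yl]cyclohepta-2,6-dien-1-one | O=C1C=C[C@@H](CCC(=C)O[Si](CC)(CC)CC)C(C)(C)C=C1
F2 | step 12 | C2 epimer of 17 (2-OH cis to H-4 and H-5) | O[C@@H]1C[C@@H]2[C@@H](CC[C@@]2(C)O[Si](CC)(CC)CC)C(C)(C)C=C1CO[Si](c1ccccc1)(c1ccccc1)C(C)(C)C
F3 | step 12 | 4-nitrobenzoate of 17 | O=C(O[C@H]1C[C@@H]2[C@@H](CC[C@@]2(C)O[Si](CC)(CC)CC)C(C)(C)C=C1CO[Si](c1ccccc1)(c1ccccc1)C(C)(C)C)c1ccc(cc1)[N+](=O)[O-]
F4 | step 22 | trimethylsilyl dienol ether of 27 (C18=C10, C20=C21) | C[Si](C)(C)OC1=C[C@@]2(C)CC[C@@H](O[Si](CC)(CC)CC)C(C)(C)O[C@@H]2C=C1
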